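Split each target that leaves the reaction phase between its two exits before you reckon anything else. It crosses into the second phase with constant 0.0188 h⁻¹ or decomposes with 0.0338 h⁻¹. Call the crossing's part of the two constants, 35.7%, the capture share. Equal constants give an even split, the mark to measure from, and this flask lies below that mark, since decomposition is faster than crossing.

starting material 1.2 M; reagent in the second phase 4.80 M; time 2.5 d; volume of the second phase over the first 2.0

- target and product in the second phase together at 2.5 d, in percent of the starting material charged
- the change that raises the amount of target and product in the second phase together at 2.5 d, in percent of the starting material charged most ("none" if none brings more than 2 percentage points) (elm / alder / cedar / none)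
- amount of target and product in the second phase together at 2.5 d, in percent of the starting material charged, after elm

- a species is counted by the starting material in it: one homo dimer A counts as two
- amounts and yields of target count product in the second phase too
- where a step has two of a species, its rate is k times that concentration squared, and two are used at each turn
- in the second phase: reagent in the second phase, product in the second phase; everything else is in the first
- charges count per volume of the first phase; a concentration in a rate is the amount of a species over the volume of its own phase; every rate counts per litre of the first phase
- run time (flask): 2.5 d

    reagent in the reaction phase ⇌ reagent in the second phase, rate k1*([reagent in the reaction phase] - [reagent in the second phase]/K1) per volume of the first phase (K1 = 0.53, k1 = 0.00774 h⁻¹)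
    target → decomposed product (k2 = 0.0338 h⁻¹)
    target ⇌ product in the second phase, rate k3*([target] - [product in the second phase]/K3) per volume of the first phase (K3 = 14.9, k3 = 0.0188 h⁻¹)
    2 starting material → homo dimer A (k4 = 2.98 × 10⁻⁵ L mol⁻¹ h⁻¹)
    target ⇌ isomer of the product (K5 = 3.32, k5 = 8.91 × 10⁻⁴ h⁻¹)
    starting material + reagent in the reaction phase → target (k6 = 0.0171 L mol⁻¹ h⁻¹)
    2 reagent in the reaction phase → homo dimer B (k7 = 0.00142 L mol⁻¹ h⁻¹)

Elm doubles the constant of the target's crossing, alder doubles that of the reagent's crossing, and cedar doubles the reagent charge.

Now climb the ladder of times. Target in the reaction phase has a mean life of 0.792 d between its exits. Next comes reagent in the reaction phase. The charge stands at 2.40 M in the second phase and feeds the reaction phase at 0.0350 M h⁻¹. Coupling and crossing back remove it with a mean life of 1.47 d, which is longer than the target's, so it climbs towards 1.24 M. The half-life of target by the forward step to the isomer of the product, 32 d, is long against the run, so leave that step out.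

Summing that rising level over 2.5 d couples 48.3% of the starting material. Treat the making as steady: the part made within the last mean life, 31.7%, still stands as target, and the rest has met the capture share. My reckoning commits to 27.1%. With the doubled constant, elm gives 30.8%. Alder gives 38.9%, and cedar, with twice the plateau, gives 41.1%, the highest.

The forecast says 27.5%, cedar and 32% after elm, on the ground that “more reagent doubles the transfer driving force”, which differs from my figures and agrees in the choice.

The simulation gives 25.5%, with cedar ahead at 13 percentage points against 8 points for alder and 3.2 points for elm, and 28.7% after elm.

The yield is held down by decomposition and the slow crossing of target together: against 25.5%, the run without the path to decomposed product reads 43.7%, and the run without the bottleneck of that crossing reads 43.0%. At 2.50 d this flask holds 10.1% as product in the second phase and 18.5% as decomposed product, a split of 35.3%. Read at 4.0 d, the same flask holds 19.5% and 36.0%, a split of 35.2%, against the capture share of 35.7%.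

Its constants were drawn at random within sensible limits; the run is a simulation.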